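**Plan**
- Cuts: (a) C3'–C4' of the side chain, between two carbons that can each carry a carboxyl group; (b) O1–C2 and C2–C3 of the pyranone ring, back to acetophenone 4 and hemiester 2; (c) the hemiester back to meso anhydride 1.
- Enabling feature: carbinol C2' and ester carbon C7' are 1,6-related (dissonant) across the four methylenes C3'–C6'. The chain therefore divides at C3'–C4' into two glutarate-type halves whose CH2–CO2H ends both become primary radicals. The C2=C3 bond of the pyranone ring is reachable from the C3' radical only by 4-exo or 5-endo closure.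
- Forward order: the pyranone ring is built first onto ring A (aryl ester, Baker–Venkataraman shift, cyclodehydration); the chain is then joined at C3'–C4' by nickel electrocatalysis; the two protecting groups come off last.
- Stereochemistry: the only stereocentre, C2', is set by catalyst-controlled methanolysis of anhydride 1. The acid arm becomes C1'/C2, the ester arm becomes C3', and C2' is never a reacting centre afterwards.

Key step: step 9

Assumption: the quinidine-derived catalyst is taken to be the pseudoenantiomer that opens 1 to (S)-2; if the sense of induction is the reverse, its quinine-derived counterpart is used and nothing else changes.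

**Step 1**
Reactants: 1 3-(tert-butyldimethylsilyloxy)glutaric anhydride
Product: 2 (3S)-3-[(tert-butyldimethylsilyl)oxy]-5-methoxy-5-oxopentanoic acid
Conditions: MeOH (10 equiv), N-[(9R)-6'-methoxycinchonan-9-yl]-3,5-bis(trifluoromethyl)benzenesulfonamide (10 mol %), t-BuOMe (0.02 M), rt
Reagents that add atoms: methanol, CO
Why: Organocatalytic alcoholytic desymmetrisation of a meso anhydride, in which the quinuclidine nitrogen delivers methanol as a general base while the sulfonamide N–H holds one of the two enantiotopic carbonyls, so that ring opening at that carbonyl alone sets the C2' stereocentre under catalyst control.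

**Step 2**
Reactants: 3 2',6'-dihydroxy-4'-methoxyacetophenone
Product: 4 2'-(benzyloxy)-6'-hydroxy-4'-methoxyacetophenone
Conditions: BnBr (1.05 equiv), K2CO3 (1.2 equiv), acetone, reflux
Reagents that add atoms: benzyl bromide, BrCc1ccccc1
Why: Williamson ether synthesis, in which the phenol left after the first benzylation is tied up in a hydrogen bond to the acetyl carbonyl and is alkylated far more slowly, so the mono-ether should dominate.

**Step 3**
Reactants: 2 (3S)-3-[(tert-butyldimethylsilyl)oxy]-5-methoxy-5-oxopentanoic acid; 4 2'-(benzyloxy)-6'-hydroxy-4'-methoxyacetophenone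
Product: 5 1-[2-acetyl-3-(benzyloxy)-5-methoxyphenyl] 5-methyl (3R)-3-[(tert-butyldimethylsilyl)oxy]pentanedioate
Conditions: N,N'-diisopropylcarbodiimide (1.2 equiv), 4-(dimethylamino)pyridine (0.2 equiv), CH2Cl2, 0 °C to rt
Reagents that add atoms: none
Why: Steglich esterification, in which the acylpyridinium derived from 2 is reactive enough to acylate the chelated, ortho-flanked phenol of 4 while the silyl ether and the methyl ester stay untouched (the descriptor changes to R only because the ranking of the two arms changes).

**Step 4**
Reactants: 5 1-[2-acetyl-3-(benzyloxy)-5-methoxyphenyl] 5-methyl (3R)-3-[(tert-butyldimethylsilyl)oxy]pentanedioate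
Product: 6 methyl (3S)-7-[2-(benzyloxy)-6-hydroxy-4-methoxyphenyl]-3-[(tert-butyldimethylsilyl)oxy]-5,7-dioxoheptanoate
Conditions: LiN(SiMe3)2 (2.5 equiv), THF, −78 to −20 °C; AcOH quench
Reagents that add atoms: none
Why: Baker–Venkataraman rearrangement, in which the kinetically formed lithium enolate of the acetyl group attacks the neighbouring aryl ester through a six-membered transition state so that the acyl group moves from oxygen to carbon (forming C2–C3) and the product rests as its dianion, the low temperature being chosen to keep the β-silyloxy ester arms from E1cB loss of silanolate.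

**Step 5**
Reactants: 6 methyl (3S)-7-[2-(benzyloxy)-6-hydroxy-4-methoxyphenyl]-3-[(tert-butyldimethylsilyl)oxy]-5,7-dioxoheptanoate
Product: 7 methyl (3S)-4-[5-(benzyloxy)-7-methoxy-4-oxo-4H-chromen-2-yl]-3-[(tert-butyldimethylsilyl)oxy]butanoate
Conditions: p-toluenesulfonic acid monohydrate (0.1 equiv), 4 Å molecular sieves, toluene, 60 °C
Reagents that add atoms: none
Why: Acid-catalysed cyclodehydration, in which the phenol adds to the side-chain carbonyl (future C2, 6-exo-trig) and loss of water gives the 4-pyranone ring fused to ring A, catalytic acid in a dry non-hydroxylic solvent being chosen so that the secondary silyl ether should survive.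

**Step 6**
Reactants: 7 methyl (3S)-4-[5-(benzyloxy)-7-methoxy-4-oxo-4H-chromen-2-yl]-3-[(tert-butyldimethylsilyl)oxy]butanoate
Product: 9 (3S)-4-[5-(benzyloxy)-7-methoxy-4-oxo-4H-chromen-2-yl]-3-[(tert-butyldimethylsilyl)oxy]butanoic acid, via trimethylstannyl ester 8 (not isolated)
Conditions: Me3SnOH (5 equiv), 1,2-dichloroethane, 80 °C; then 0.1 M aq HCl wash
Reagents that add atoms: trimethyltin hydroxide, C[Sn](C)(C)O
Why: Trimethyltin hydroxide ester cleavage, in which the tin hydroxide attacks the methyl ester carbonyl under nearly neutral conditions to give the stannyl ester that is protonated on work-up, so that the hydroxide-sensitive pyranone ring and the β-silyloxy group (prone to elimination under saponification) are spared.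

**Step 7**
Reactants: 9 (3S)-4-[5-(benzyloxy)-7-methoxy-4-oxo-4H-chromen-2-yl]-3-[(tert-butyldimethylsilyl)oxy]butanoic acid; 10 N-hydroxyphthalimide
Product: 11 1,3-dioxoisoindolin-2-yl (3S)-4-[5-(benzyloxy)-7-methoxy-4-oxo-4H-chromen-2-yl]-3-[(tert-butyldimethylsilyl)oxy]butanoate (fragment 1)
Conditions: N,N'-diisopropylcarbodiimide (1.1 equiv), 4-(dimethylamino)pyridine (0.1 equiv), CH2Cl2, rt
Reagents that add atoms: none
Why: Carbodiimide (Steglich-type) esterification with the acidic N-hydroxyphthalimide, which should give the redox-active ester under neutral conditions that touch neither the stereocentre nor the chromone.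

**Step 8**
Reactants: 12 glutaric acid monomethyl ester; 10 N-hydroxyphthalimide
Product: 13 1,3-dioxoisoindolin-2-yl methyl pentanedioate (fragment 2)
Conditions: N,N'-diisopropylcarbodiimide (1.1 equiv), 4-(dimethylamino)pyridine (0.1 equiv), CH2Cl2, rt
Reagents that add atoms: none
Why: The same carbodiimide esterification as in step 7, applied to a simple unhindered acid.

**Step 9**
Reactants: 11 fragment 1 (1 equiv); 13 fragment 2 (3 equiv)
Product: 14 methyl (6R)-7-[5-(benzyloxy)-7-methoxy-4-oxo-4H-chromen-2-yl]-6-[(tert-butyldimethylsilyl)oxy]heptanoate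
Conditions: NiCl2(dme) (20 mol %), 2,2':6',2''-terpyridine (20 mol %), AgNO3 (0.3 equiv), DMF, Mg anode, reticulated vitreous carbon cathode, undivided cell, constant current, rt; aq NH4Cl work-up
Reagents that add atoms: none
Why: This is a nickel-electrocatalytic doubly decarboxylative coupling, a reductive cross-electrophile coupling of two redox-active esters and the modern relative of mixed Kolbe electrolysis: electron transfer from the cathode or from low-valent terpyridine-ligated nickel cleaves the N–O bond of each N-acyloxyphthalimide and releases phthalimide anion, CO2 and a primary radical (C3' from 11, C4' from 13). The two radicals are trapped successively at the nickel centre and the resulting dialkylnickel species collapses by reductive elimination to the C3'–C4' bond, the Mg anode supplying the electrons and the silver deposited from AgNO3 keeping the cathode active. No ring is closed and no stereocentre is made, and C2', being β to the radical centre, should keep its configuration (the descriptor becomes R only because C3' now ranks below C1'). The selectivity needed is cross- over homo-coupling, which two primary radicals do not provide on their own, so the cheap ester 13 is used in threefold excess and its dimer, dimethyl suberate, is removed by chromatography. The redox-active esters are reduced at a far less negative potential than the electron-rich 5,7-dialkoxychromone, and the C3' radical could add to C2=C3 only by a 4-exo or 5-endo closure, so the pyranone ring should remain a spectator.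

**Step 10**
Reactants: 14 methyl (6R)-7-[5-(benzyloxy)-7-methoxy-4-oxo-4H-chromen-2-yl]-6-[(tert-butyldimethylsilyl)oxy]heptanoate
Product: 15 methyl (6R)-7-[5-(benzyloxy)-7-methoxy-4-oxo-4H-chromen-2-yl]-6-hydroxyheptanoate
Conditions: HF·pyridine, pyridine/THF, 0 °C to rt
Reagents that add atoms: none
Why: Fluoride-induced cleavage of the silyl ether under mildly acidic buffered conditions, chosen over basic fluoride so that the methyl ester and the vinylogously acidic C1' position (risk of E1cB across C1'–C2') are not endangered.

**Step 11**
Reactants: 15 methyl (6R)-7-[5-(benzyloxy)-7-methoxy-4-oxo-4H-chromen-2-yl]-6-hydroxyheptanoate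
Product: 16 penithochromone O, methyl (6R)-6-hydroxy-7-(5-hydroxy-7-methoxy-4-oxo-4H-chromen-2-yl)heptanoate
Conditions: H2 (1 atm), Pd on carbon (10 wt %), EtOAc, rt
Reagents that add atoms: none
Why: Catalytic hydrogenolysis of the aryl benzyl ether, which at 1 atm should be much faster than saturation of the chromone C2=C3 bond, the reaction being stopped as soon as 15 is consumed.

**Compound list**
1 | 3-(tert-butyldimethylsilyloxy)glutaric anhydride | CC(C)(C)[Si](C)(C)OC1CC(=O)OC(=O)C1 | starting material
2 | (3S)-3-[(tert-butyldimethylsilyl)oxy]-5-methoxy-5-oxopentanoic acid | COC(=O)C[C@@H](O[Si](C)(C)C(C)(C)C)CC(=O)O | intermediate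
3 | 2',6'-dihydroxy-4'-methoxyacetophenone | CC(=O)c1c(O)cc(OC)cc1O | starting material
4 | 2'-(benzyloxy)-6'-hydroxy-4'-methoxyacetophenone | CC(=O)c1c(O)cc(OC)cc1OCc1ccccc1 | intermediate
5 | 1-[2-acetyl-3-(benzyloxy)-5-methoxyphenyl] 5-methyl (3R)-3-[(tert-butyldimethylsilyl)oxy]pentanedioate | COC(=O)C[C@@H](O[Si](C)(C)C(C)(C)C)CC(=O)Oc1cc(OC)cc(OCc2ccccc2)c1C(C)=O | intermediate
6 | methyl (3S)-7-[2-(benzyloxy)-6-hydroxy-4-methoxyphenyl]-3-[(tert-butyldimethylsilyl)oxy]-5,7-dioxoheptanoate | COC(=O)C[C@@H](O[Si](C)(C)C(C)(C)C)CC(=O)CC(=O)c1c(O)cc(OC)cc1OCc1ccccc1 | intermediate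
7 | methyl (3S)-4-[5-(benzyloxy)-7-methoxy-4-oxo-4H-chromen-2-yl]-3-[(tert-butyldimethylsilyl)oxy]butanoate | COC(=O)C[C@@H](O[Si](C)(C)C(C)(C)C)Cc1cc(=O)c2c(OCc3ccccc3)cc(OC)cc2o1 | intermediate
8 | trimethylstannyl (3S)-4-[5-(benzyloxy)-7-methoxy-4-oxo-4H-chromen-2-yl]-3-[(tert-butyldimethylsilyl)oxy]butanoate | C[Sn](C)(C)OC(=O)C[C@@H](O[Si](C)(C)C(C)(C)C)Cc1cc(=O)c2c(OCc3ccccc3)cc(OC)cc2o1 | intermediate
9 | (3S)-4-[5-(benzyloxy)-7-methoxy-4-oxo-4H-chromen-2-yl]-3-[(tert-butyldimethylsilyl)oxy]butanoic acid | O=C(O)C[C@@H](O[Si](C)(C)C(C)(C)C)Cc1cc(=O)c2c(OCc3ccccc3)cc(OC)cc2o1 | intermediate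
10 | N-hydroxyphthalimide | O=C1c2ccccc2C(=O)N1O | starting material
11 | 1,3-dioxoisoindolin-2-yl (3S)-4-[5-(benzyloxy)-7-methoxy-4-oxo-4H-chromen-2-yl]-3-[(tert-butyldimethylsilyl)oxy]butanoate (fragment 1) | O=C(C[C@@H](O[Si](C)(C)C(C)(C)C)Cc1cc(=O)c2c(OCc3ccccc3)cc(OC)cc2o1)ON1C(=O)c2ccccc2C1=O | intermediate
12 | glutaric acid monomethyl ester | COC(=O)CCCC(=O)O | starting material
13 | 1,3-dioxoisoindolin-2-yl methyl pentanedioate (fragment 2) | COC(=O)CCCC(=O)ON1C(=O)c2ccccc2C1=O | intermediate
14 | methyl (6R)-7-[5-(benzyloxy)-7-methoxy-4-oxo-4H-chromen-2-yl]-6-[(tert-butyldimethylsilyl)oxy]heptanoate | COC(=O)CCCC[C@@H](O[Si](C)(C)C(C)(C)C)Cc1cc(=O)c2c(OCc3ccccc3)cc(OC)cc2o1 | intermediate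
15 | methyl (6R)-7-[5-(benzyloxy)-7-methoxy-4-oxo-4H-chromen-2-yl]-6-hydroxyheptanoate | COC(=O)CCCC[C@@H](O)Cc1cc(=O)c2c(OCc3ccccc3)cc(OC)cc2o1 | intermediate
16 | penithochromone O, methyl (6R)-6-hydroxy-7-(5-hydroxy-7-methoxy-4-oxo-4H-chromen-2-yl)heptanoate | COC(=O)CCCC[C@@H](O)Cc1cc(=O)c2c(O)cc(OC)cc2o1 | target

**Step count**
Total: 11 steps. Longest linear sequence: 9 steps (1, 3, 4, 5, 6, 7, 9, 10, 11, from anhydride 1).

**Steps most likely to fail**

Step 9. What may go wrong: the two primary radicals pair without intrinsic preference, so homo-dimerisation of each partner and hydrogen capture by the C3' radical may consume fragment 1, or the nickel alkyl derived from 11 may lose silanolate across C2'–C3'. The fallback sets out from 11 and keeps the C3'–C4' disconnection, but only 11 serves as the radical source; the C4'–C7' unit arrives as a nucleophile by transmetalation. Bis(4-methoxy-4-oxobutyl)zinc F1 is prepared from methyl 4-iodobutanoate and Et2Zn by iodine–zinc exchange (CuI cat., neat, 50 °C, volatiles removed). It is then coupled with 11 in a nickel-catalysed decarboxylative Negishi-type alkyl–alkyl coupling (NiCl2(dme), 4,4'-di-tert-butyl-2,2'-bipyridine, THF/DMF, rt). This should give 14 directly, where the route is rejoined.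

Step 4. What may go wrong: deprotonation α to the aryl ester instead of at the acetyl group, followed by expulsion of silanolate (E1cB) or of the aryloxide (ketene formation) before the acyl shift occurs. The fallback sets out from 2 and 4 and delivers the acyl group intermolecularly to an enolate formed beforehand, so that no free amide base meets the β-silyloxy acyl donor. Acid 2 is converted with 1,1'-carbonyldiimidazole (THF, rt) into the acyl imidazole methyl (3S)-3-[(tert-butyldimethylsilyl)oxy]-5-(1H-imidazol-1-yl)-5-oxopentanoate F2. This is added at −78 °C to two equivalents of ketone 4 that has been doubly deprotonated with LiN(SiMe3)2 in THF. Claisen-type C-acylation of the enolate and an acetic acid quench should give diketone 6, where the route is rejoined.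

Step 5. What may go wrong: acid-induced loss of the silyl group during ring closure, or loss of silanol across C1'–C2' to a conjugated 2-alkenylchromone. The fallback sets out from 6 and closes the ring under conditions that remove the silyl group on purpose (HCl in MeOH, rt). This should give the hydroxy ester methyl (3S)-4-[5-(benzyloxy)-7-methoxy-4-oxo-4H-chromen-2-yl]-3-hydroxybutanoate F3. The alcohol is then silylated again (tert-butyldimethylsilyl trifluoromethanesulfonate, 2,6-lutidine, CH2Cl2, 0 °C) to come back to 7.

**Further compounds**
F1 | step 9 | bis(4-methoxy-4-oxobutyl)zinc | COC(=O)CCC[Zn]CCCC(=O)OC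
F2 | step 4 | methyl (3S)-3-[(tert-butyldimethylsilyl)oxy]-5-(1H-imidazol-1-yl)-5-oxopentanoate | COC(=O)C[C@@H](O[Si](C)(C)C(C)(C)C)CC(=O)n1ccnc1
F3 | step 5 | methyl (3S)-4-[5-(benzyloxy)-7-methoxy-4-oxo-4H-chromen-2-yl]-3-hydroxybutanoate | COC(=O)C[C@@H](O)Cc1cc(=O)c2c(OCc3ccccc3)cc(OC)cc2o1
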